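**Retrosynthetic overview**

1. Ring numbering used below: O1, O2, C3 (acetic acid arm), C4 (methyl), C5, C6 (methyl and side chain); C8 is the side-chain stereocenter. The phenyl ring is bought and the 1,2-dioxane is the only ring built (step 15).
2. Key disconnection C3–C4: a 6-exo vinyl-radical closure of the 1,2-dioxane with the O1–O2 bond already in place. The enabling feature is that C3 carries both O2 and the CH2CO2H arm, so it can be the β-carbon of a β-peroxyacryloyl acceptor, while C4 is the internal carbon of a propargyl group on C6, five atoms away through C5–C6–O1–O2.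
3. The acid is carried as an N-acyl oxazolidinone that activates the acceptor (Yb chelate) and sets C3. C4 is then set by diimide reduction of the exocyclic methylene, and the auxiliary leaves in the last step.
4. C6–O1 comes from inverting perhydrolysis of a 2,2-disubstituted oxetane (Sharpless epoxidation, Red-Al opening, ring closure); the propargyl arm is grown from the oxetane-derived CH2CH2OH.
5. C8 comes from (S)-3-bromo-2-methylpropan-1-ol, joined to the phenylalkyl chain by copper-catalysed Grignard coupling.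

Key step: step 15

Remark: (8-bromooctyl)benzene, (S)-3-bromo-2-methylpropan-1-ol, (R)-4-(diphenylmethyl)-1,3-oxazolidin-2-one and propiolic acid are taken as commercial; anhydrous ethereal H2O2 is prepared by extraction and handled behind a shield.

**Route**

Step 1
Reactants: 1 (8-bromooctyl)benzene; 2 (2S)-3-bromo-2-methylpropan-1-ol
Product: 4 (2R)-2-methyl-11-phenylundecan-1-ol, via Grignard reagent 3 (not isolated)
Conditions: Mg, THF, 40 °C (3, 2.5 equiv); then 2, Li2CuCl4 (cat.), THF, −20 °C to rt
Reagents that add atoms: none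
Why: Copper-catalysed Grignard cross-coupling at the primary C–Br bond should join the chain without touching the stereocenter of 2 (the future C8); the first equivalent of 3 only deprotonates the hydroxyl.

Step 2
Reactants: 4 (2R)-2-methyl-11-phenylundecan-1-ol
Product: 5 (2R)-1-iodo-2-methyl-11-phenylundecane
Conditions: I2, PPh3, imidazole, CH2Cl2, 0 °C to rt
Reagents that add atoms: iodine, II
Why: Appel-type iodination of a primary alcohol; the stereocenter is not involved.

Step 3
Reactants: 5 (2R)-1-iodo-2-methyl-11-phenylundecane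
Product: 6 (4R)-4-methyl-13-phenyltridec-1-yne
Conditions: LiC≡CH·H2NCH2CH2NH2, DMSO, rt
Reagents that add atoms: lithium acetylide–ethylenediamine complex, [Li+].[C-]#C.NCCN
Why: SN2 alkynylation of a primary iodide in a dipolar aprotic solvent.

Step 4
Reactants: 6 (4R)-4-methyl-13-phenyltridec-1-yne
Product: 9 (2E,5R)-3,5-dimethyl-14-phenyltetradec-2-en-1-ol, via alkenylalane 7 (not isolated), via lithium aluminate 8 (not isolated)
Conditions: Me3Al, Cp2ZrCl2 (cat.), CH2Cl2, 0 °C to rt; then n-BuLi, THF, −78 °C; then (CH2O)n, −78 °C to rt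
Reagents that add atoms: trimethylaluminium, C[Al](C)C; paraformaldehyde (as formaldehyde), C=O
Why: Negishi zirconium-catalysed carboalumination adds CH3 and Al syn across the alkyne, and hydroxymethylation of the aluminate with retention should give the E allylic alcohol.

Step 5
Reactants: 9 (2E,5R)-3,5-dimethyl-14-phenyltetradec-2-en-1-ol
Product: 10 [(2S,3S)-3-methyl-3-[(2R)-2-methyl-11-phenylundecyl]oxiran-2-yl]methanol
Conditions: Ti(OiPr)4 (cat.), L-(+)-diethyl tartrate, t-BuOOH, 4 Å sieves, CH2Cl2, −20 °C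
Reagents that add atoms: tert-butyl hydroperoxide, CC(C)(C)OO
Why: Sharpless asymmetric epoxidation; the L-(+)-tartrate catalyst selects the alkene face that gives the (2S,3S) epoxide and so fixes the tertiary C–O center that becomes C6, independently of the remote C8.

Step 6
Reactants: 10 [(2S,3S)-3-methyl-3-[(2R)-2-methyl-11-phenylundecyl]oxiran-2-yl]methanol
Product: 11 (3S,5R)-3,5-dimethyl-14-phenyltetradecane-1,3-diol
Conditions: NaAlH2(OCH2CH2OCH3)2, THF, 0 °C to rt
Reagents that add atoms: none
Why: Alkoxide-directed hydride delivery to C2 of the 2,3-epoxy alcohol (Red-Al opening) should give the 1,3-diol; the tertiary C–O bond is untouched.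

Step 7
Reactants: 11 (3S,5R)-3,5-dimethyl-14-phenyltetradecane-1,3-diol
Product: 13 (2S)-2-methyl-2-[(2R)-2-methyl-11-phenylundecyl]oxetane, via primary tosylate 12 (not isolated)
Conditions: TsCl, KOtBu, THF, 0 °C to rt
Reagents that add atoms: none
Why: Selective tosylation of the primary hydroxyl and 4-exo-tet Williamson closure by the tertiary alkoxide; the configuration at the tertiary carbon is retained because its C–O bond is not broken.

Step 8
Reactants: 13 (2S)-2-methyl-2-[(2R)-2-methyl-11-phenylundecyl]oxetane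
Product: 14 (3R,5R)-3-hydroperoxy-3,5-dimethyl-14-phenyltetradecan-1-ol
Conditions: H2O2 (anhydrous, in Et2O), Me3SiOTf (cat.), Et2O, −78 to 0 °C
Reagents that add atoms: hydrogen peroxide, OO
Why: Lewis acid-promoted perhydrolysis of a 2,2-disubstituted oxetane at the tertiary carbon proceeds SN2-like with inversion, which installs O1 on C6 in the configuration of the target.

Step 9
Reactants: 14 (3R,5R)-3-hydroperoxy-3,5-dimethyl-14-phenyltetradecan-1-ol
Product: 15 (3R,5R)-3-[(2-methoxypropan-2-yl)peroxy]-3,5-dimethyl-14-phenyltetradecan-1-ol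
Conditions: 2-methoxypropene (1.1 equiv), PPTS (cat.), CH2Cl2, −20 °C
Reagents that add atoms: 2-methoxypropene, COC(C)=C
Why: Acid-catalysed addition of the hydroperoxide to the enol ether gives the base-stable perketal; the hydroperoxide, the stronger acid and an α-effect nucleophile, should react ahead of the primary alcohol.

Step 10
Reactants: 15 (3R,5R)-3-[(2-methoxypropan-2-yl)peroxy]-3,5-dimethyl-14-phenyltetradecan-1-ol
Product: 16 (3R,5R)-3-[(2-methoxypropan-2-yl)peroxy]-3,5-dimethyl-14-phenyltetradecanal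
Conditions: Dess–Martin periodinane, NaHCO3, CH2Cl2, 0 °C to rt
Reagents that add atoms: none
Why: Buffered Dess–Martin oxidation of a primary alcohol leaves the perketal and the O–O bond intact.

Step 11
Reactants: 16 (3R,5R)-3-[(2-methoxypropan-2-yl)peroxy]-3,5-dimethyl-14-phenyltetradecanal
Product: 17 (4R,6R)-4-[(2-methoxypropan-2-yl)peroxy]-4,6-dimethyl-15-phenylpentadec-1-yne
Conditions: dimethyl (1-diazo-2-oxopropyl)phosphonate, K2CO3, MeOH, 0 °C to rt
Reagents that add atoms: dimethyl (1-diazo-2-oxopropyl)phosphonate, CC(=O)C(=[N+]=[N-])P(=O)(OC)OC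
Why: Ohira–Bestmann (Seyferth–Gilbert) homologation turns the aldehyde carbon into the internal alkyne carbon (the future C4); aldehyde capture by the phosphonate anion should outrun β-elimination of the perketal, as it does with β-silyloxy aldehydes.

Step 12
Reactants: 17 (4R,6R)-4-[(2-methoxypropan-2-yl)peroxy]-4,6-dimethyl-15-phenylpentadec-1-yne
Product: 18 (4R,6R)-4-hydroperoxy-4,6-dimethyl-15-phenylpentadec-1-yne
Conditions: AcOH/THF/H2O (4:2:1), rt
Reagents that add atoms: none
Why: Mild acid hydrolysis of the perketal frees the tertiary hydroperoxide, which has no α-hydrogen and is stable.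

Step 13
Reactants: 19 (4R)-4-(diphenylmethyl)-1,3-oxazolidin-2-one; 20 propiolic acid
Product: 23 (4R)-4-(diphenylmethyl)-3-(prop-2-ynoyl)-1,3-oxazolidin-2-one, via mixed pivalic anhydride 21 (not isolated), via lithium oxazolidinide 22 (not isolated)
Conditions: 20, PivCl, Et3N, THF, −20 °C; 19, n-BuLi, THF, −78 °C; combine, −78 to 0 °C
Reagents that add atoms: none
Why: N-Acylation of the lithiated oxazolidinone by a mixed anhydride, which reacts at the less hindered propioloyl carbonyl.

Step 14
Reactants: 18 (4R,6R)-4-hydroperoxy-4,6-dimethyl-15-phenylpentadec-1-yne; 23 (4R)-4-(diphenylmethyl)-3-(prop-2-ynoyl)-1,3-oxazolidin-2-one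
Product: 24 (4R)-4-(diphenylmethyl)-3-[(2E)-3-{[(4R,6R)-4,6-dimethyl-15-phenylpentadec-1-yn-4-yl]peroxy}prop-2-enoyl]-1,3-oxazolidin-2-one
Conditions: N-methylmorpholine (cat.), CH2Cl2, 0 °C; used at once
Reagents that add atoms: none
Why: Proposed new method: amine-catalysed conjugate addition of the hydroperoxide to the ynoyl imide through the β-ammonium acrylate should give the E vinylogous peroxy ester by addition–elimination; the closest known reactions are the amine-catalysed addition of alcohols to propiolates giving (E)-β-alkoxyacrylates and base-mediated conjugate additions of hydroperoxides to enones and enoates.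

Step 15
Reactants: 24 (4R)-4-(diphenylmethyl)-3-[(2E)-3-{[(4R,6R)-4,6-dimethyl-15-phenylpentadec-1-yn-4-yl]peroxy}prop-2-enoyl]-1,3-oxazolidin-2-one
Product: 26 (4R)-4-(diphenylmethyl)-3-{[(3S,6R)-6-methyl-4-methylidene-6-[(2R)-2-methyl-11-phenylundecyl]-1,2-dioxan-3-yl]acetyl}-1,3-oxazolidin-2-one, via exocyclic (E)-vinylstannane 25 (not isolated)
Conditions: Yb(OTf)3 (1.1 equiv), CH2Cl2/THF (4:1), −78 °C; Bu3SnH (2 equiv, slow addition), Et3B (cat.), air; then p-TsOH·H2O, CH2Cl2, 0 °C
Reagents that add atoms: none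
Why: Proposed new method: Et3B/O2 generates Bu3Sn•, which adds reversibly to the terminal alkyne carbon to give the vinyl radical at C4; this closes onto C3, the β-carbon of the Yb(OTf)3-chelated β-peroxyacryloyl imide, the α-acyl radical takes hydrogen from Bu3SnH, and acid ipso-protodestannylation of 25 leaves the exocyclic methylene. The closest known reactions are hydrostannylative vinyl-radical cyclisations of enynes, radical cyclisations of β-alkoxyacrylates to cyclic ethers, and Lewis acid-promoted, oxazolidinone-controlled radical conjugate additions; what is new is that the tether oxygen is part of a peroxide. The 1,2-dioxane ring (O1, O2, C3–C6) closes in the 6-exo-trig mode through a chair-like transition state. The new stereocenter C3 is set by the auxiliary: in the s-cis chelate the diphenylmethyl group covers one face of C3 and the radical enters from the other, which should give 3S irrespective of C6, whose methyl and CH2R arms are too alike to direct. The step needs the radical chain to spare the O–O bond; this rests on the slow attack of tin radicals on hindered dialkyl peroxides compared with addition to the alkyne, on O1 being γ to C4 (only a strained four-membered substitution is open), and on excess Bu3SnH reducing the cyclised radical before it can expel O1. The 6-exo closure onto the activated acceptor must also outrun 1,5-hydrogen transfer from C8–H.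

Step 16
Reactants: 26 (4R)-4-(diphenylmethyl)-3-{[(3S,6R)-6-methyl-4-methylidene-6-[(2R)-2-methyl-11-phenylundecyl]-1,2-dioxan-3-yl]acetyl}-1,3-oxazolidin-2-one
Product: 27 (4R)-4-(diphenylmethyl)-3-{[(3S,4S,6R)-4,6-dimethyl-6-[(2R)-2-methyl-11-phenylundecyl]-1,2-dioxan-3-yl]acetyl}-1,3-oxazolidin-2-one
Conditions: KO2C–N=N–CO2K (excess), AcOH (slow addition), CH2Cl2, 0 °C to rt
Reagents that add atoms: none
Why: Diimide reduction adds H2 suprafacially and spares the O–O bond; in the chair with the bulky acylmethyl arm at C3 equatorial, the cis-related C6 chain is axial and, together with the C3 arm, shields the lower face of the exocyclic alkene, so hydrogen should add from the upper face and leave the new C4 methyl cis to both (4S).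

Step 17
Reactants: 27 (4R)-4-(diphenylmethyl)-3-{[(3S,4S,6R)-4,6-dimethyl-6-[(2R)-2-methyl-11-phenylundecyl]-1,2-dioxan-3-yl]acetyl}-1,3-oxazolidin-2-one
Product: 29 2-[(3S,4S,6R)-4,6-dimethyl-6-[(2R)-2-methyl-11-phenylundecyl]-1,2-dioxan-3-yl]acetic acid, via peroxy acid 28 (not isolated)
Conditions: LiOH, H2O2, THF/H2O (3:1), 0 °C; then Na2SO3 (aq); then HCl (1 M)
Reagents that add atoms: hydrogen peroxide, OO
Why: Lithium hydroperoxide cleaves the exocyclic imide carbonyl selectively, sulfite reduces the peroxy acid but not the hindered dialkyl peroxide, and no stereocenter is touched.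

**Compound list**

1 | (8-bromooctyl)benzene | BrCCCCCCCCc1ccccc1 | starting material
2 | (2S)-3-bromo-2-methylpropan-1-ol | OC[C@H](C)CBr | starting material
3 | (8-phenyloctyl)magnesium bromide | Br[Mg]CCCCCCCCc1ccccc1 | intermediate
4 | (2R)-2-methyl-11-phenylundecan-1-ol | OC[C@H](C)CCCCCCCCCc1ccccc1 | intermediate
5 | (2R)-1-iodo-2-methyl-11-phenylundecane | IC[C@H](C)CCCCCCCCCc1ccccc1 | intermediate
6 | (4R)-4-methyl-13-phenyltridec-1-yne | C#CC[C@H](C)CCCCCCCCCc1ccccc1 | intermediate
7 | dimethyl[(1E,4R)-2,4-dimethyl-13-phenyltridec-1-en-1-yl]alane | C[Al](C)/C=C(\C)C[C@H](C)CCCCCCCCCc1ccccc1 | intermediate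
8 | lithium butyl(dimethyl)[(1E,4R)-2,4-dimethyl-13-phenyltridec-1-en-1-yl]aluminate | [Li+].CCCC[Al-](C)(C)/C=C(\C)C[C@H](C)CCCCCCCCCc1ccccc1 | intermediate
9 | (2E,5R)-3,5-dimethyl-14-phenyltetradec-2-en-1-ol | OC/C=C(\C)C[C@H](C)CCCCCCCCCc1ccccc1 | intermediate
10 | [(2S,3S)-3-methyl-3-[(2R)-2-methyl-11-phenylundecyl]oxiran-2-yl]methanol | C[C@H](CCCCCCCCCc1ccccc1)C[C@]1(C)O[C@H]1CO | intermediate
11 | (3S,5R)-3,5-dimethyl-14-phenyltetradecane-1,3-diol | C[C@H](CCCCCCCCCc1ccccc1)C[C@@](O)(C)CCO | intermediate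
12 | (3S,5R)-3-hydroxy-3,5-dimethyl-14-phenyltetradecyl 4-methylbenzenesulfonate | C[C@H](CCCCCCCCCc1ccccc1)C[C@@](O)(C)CCOS(=O)(=O)c1ccc(C)cc1 | intermediate
13 | (2S)-2-methyl-2-[(2R)-2-methyl-11-phenylundecyl]oxetane | C[C@H](CCCCCCCCCc1ccccc1)C[C@@]1(C)CCO1 | intermediate
14 | (3R,5R)-3-hydroperoxy-3,5-dimethyl-14-phenyltetradecan-1-ol | C[C@H](CCCCCCCCCc1ccccc1)C[C@](OO)(C)CCO | intermediate
15 | (3R,5R)-3-[(2-methoxypropan-2-yl)peroxy]-3,5-dimethyl-14-phenyltetradecan-1-ol | C[C@H](CCCCCCCCCc1ccccc1)C[C@](OOC(C)(C)OC)(C)CCO | intermediate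
16 | (3R,5R)-3-[(2-methoxypropan-2-yl)peroxy]-3,5-dimethyl-14-phenyltetradecanal | C[C@H](CCCCCCCCCc1ccccc1)C[C@](OOC(C)(C)OC)(C)CC=O | intermediate
17 | (4R,6R)-4-[(2-methoxypropan-2-yl)peroxy]-4,6-dimethyl-15-phenylpentadec-1-yne | C[C@H](CCCCCCCCCc1ccccc1)C[C@](OOC(C)(C)OC)(C)CC#C | intermediate
18 | (4R,6R)-4-hydroperoxy-4,6-dimethyl-15-phenylpentadec-1-yne | C[C@H](CCCCCCCCCc1ccccc1)C[C@](OO)(C)CC#C | intermediate
19 | (4R)-4-(diphenylmethyl)-1,3-oxazolidin-2-one | O=C1N[C@H](C(c2ccccc2)c2ccccc2)CO1 | starting material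
20 | propiolic acid | C#CC(=O)O | starting material
21 | 2,2-dimethylpropanoic prop-2-ynoic anhydride | C#CC(=O)OC(=O)C(C)(C)C | intermediate
22 | lithium (4R)-4-(diphenylmethyl)-2-oxo-1,3-oxazolidin-3-ide | [Li+].O=C1[N-][C@H](C(c2ccccc2)c2ccccc2)CO1 | intermediate
23 | (4R)-4-(diphenylmethyl)-3-(prop-2-ynoyl)-1,3-oxazolidin-2-one | C#CC(=O)N1C(=O)OC[C@H]1C(c1ccccc1)c1ccccc1 | intermediate
24 | (4R)-4-(diphenylmethyl)-3-[(2E)-3-{[(4R,6R)-4,6-dimethyl-15-phenylpentadec-1-yn-4-yl]peroxy}prop-2-enoyl]-1,3-oxazolidin-2-one | C[C@H](CCCCCCCCCc1ccccc1)C[C@](OO/C=C/C(=O)N1C(=O)OC[C@H]1C(c1ccccc1)c1ccccc1)(C)CC#C | intermediate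
25 | (4R)-4-(diphenylmethyl)-3-{[(3S,4E,6R)-6-methyl-6-[(2R)-2-methyl-11-phenylundecyl]-4-[(tributylstannyl)methylidene]-1,2-dioxan-3-yl]acetyl}-1,3-oxazolidin-2-one | C[C@H](CCCCCCCCCc1ccccc1)C[C@]1(C)C/C(=C\[Sn](CCCC)(CCCC)CCCC)[C@H](CC(=O)N2C(=O)OC[C@H]2C(c2ccccc2)c2ccccc2)OO1 | intermediate
26 | (4R)-4-(diphenylmethyl)-3-{[(3S,6R)-6-methyl-4-methylidene-6-[(2R)-2-methyl-11-phenylundecyl]-1,2-dioxan-3-yl]acetyl}-1,3-oxazolidin-2-one | C[C@H](CCCCCCCCCc1ccccc1)C[C@]1(C)CC(=C)[C@H](CC(=O)N2C(=O)OC[C@H]2C(c2ccccc2)c2ccccc2)OO1 | intermediate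
27 | (4R)-4-(diphenylmethyl)-3-{[(3S,4S,6R)-4,6-dimethyl-6-[(2R)-2-methyl-11-phenylundecyl]-1,2-dioxan-3-yl]acetyl}-1,3-oxazolidin-2-one | C[C@H](CCCCCCCCCc1ccccc1)C[C@]1(C)C[C@H](C)[C@H](CC(=O)N2C(=O)OC[C@H]2C(c2ccccc2)c2ccccc2)OO1 | intermediate
28 | 2-[(3S,4S,6R)-4,6-dimethyl-6-[(2R)-2-methyl-11-phenylundecyl]-1,2-dioxan-3-yl]ethaneperoxoic acid | C[C@H](CCCCCCCCCc1ccccc1)C[C@]1(C)C[C@H](C)[C@H](CC(=O)OO)OO1 | intermediate
29 | 2-[(3S,4S,6R)-4,6-dimethyl-6-[(2R)-2-methyl-11-phenylundecyl]-1,2-dioxan-3-yl]acetic acid | C[C@H](CCCCCCCCCc1ccccc1)C[C@]1(C)C[C@H](C)[C@H](CC(=O)O)OO1 | target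

**Step count**

Total: 17 steps. Longest linear sequence: 16 steps (steps 1–12 and 14–17; step 13 makes the second fragment).

**Steps most likely to fail, and fallbacks**

Step 15 (proposed new method). The tin radical chain may be diverted by the peroxide: homolytic attack of Bu3Sn• on the O–O bond, 1,5-hydrogen transfer from C8–H to the vinyl radical, or epoxide-forming O–O scission of the cyclised radical before hydrogen transfer. The fallback gives up the C–C ring closure and closes the ring at O2–C3 by known chemistry, at the cost of stereocontrol at C6 and C3. It sets out from 5 and returns at 29. Commercial (4R)-4-benzyl-3-propanoyl-1,3-oxazolidin-2-one would be alkylated with 2,3-dibromopropene (NaN(SiMe3)2, THF, −78 °C; Evans alkylation) to the bromoallyl imide F1 and reduced (LiBH4) to (2S)-4-bromo-2-methylpent-4-en-1-ol F2. Iodide 5 would be converted (Zn, LiCl, THF) into the alkylzinc iodide F3 and joined to F2 by Negishi coupling (Pd(OAc)2, SPhos) to the methylidene alcohol F4. Dess–Martin oxidation to the aldehyde F5 (used crude) and Wittig olefination (Ph3P=CHCO2Me) would give the diene ester F6. Cobalt-catalysed hydroperoxysilylation of the 1,1-disubstituted alkene (Co(acac)2, O2, Et3SiH; Mukaiyama–Isayama) would give the tertiary silyl peroxide F7 together with its C6 epimer. Bu4NF (THF, 0 °C) would cleave the Si–O bond and let the peroxide anion add to the enoate in the same flask, giving the dioxane methyl ester F8, to be separated from its diastereomers by chromatography. LiOH hydrolysis returns to 29.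

Step 14 (proposed new method). Amine-initiated oligomerisation of the ynoyl imide, or attack of the peroxide on the imide carbonyl (acyl transfer), may outrun conjugate addition. The fallback avoids both amine and peroxide anion and uses two established acid-catalysed reaction types: addition of a hydroperoxide to an enol ether, and alkoxy exchange at a β-alkoxyacrylate. It sets out from 18 and 19 and returns at 24. Oxazolidinone 19 would be acylated (n-BuLi; commercial (E)-3-ethoxyacryloyl chloride) to the ethoxyacryloyl imide F9. The ethoxy group would then be exchanged for hydroperoxide 18 (PPTS cat., toluene, reduced pressure to remove ethanol) by addition to the protonated enol ether and loss of ethanol, giving 24.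

Step 9. Ketalisation may not discriminate, with the primary hydroxyl competing with the hydroperoxide. The fallback replaces selective protection by exhaustive protection and selective deprotection. It sets out from 14 and returns at 15. Excess 2-methoxypropene (PPTS) would give the bis-protected perketal ether F10; brief methanolysis (PPTS, MeOH, 0 °C) should cleave only the O,O-ketal, whose ether oxygen is far more basic than the peroxy oxygen, and return 15.

**Further compounds**

F1 | step 15 | (4R)-4-benzyl-3-[(2S)-4-bromo-2-methylpent-4-enoyl]-1,3-oxazolidin-2-one | C=C(Br)C[C@H](C)C(=O)N1C(=O)OC[C@H]1Cc1ccccc1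
F2 | step 15 | (2S)-4-bromo-2-methylpent-4-en-1-ol | OC[C@@H](C)CC(Br)=C
F3 | step 15 | [(2R)-2-methyl-11-phenylundecyl]zinc iodide | I[Zn]C[C@H](C)CCCCCCCCCc1ccccc1
F4 | step 15 | (2S,6R)-2,6-dimethyl-4-methylidene-15-phenylpentadecan-1-ol | OC[C@@H](C)CC(=C)C[C@H](C)CCCCCCCCCc1ccccc1
F5 | step 15 | (2S,6R)-2,6-dimethyl-4-methylidene-15-phenylpentadecanal | O=C[C@@H](C)CC(=C)C[C@H](C)CCCCCCCCCc1ccccc1
F6 | step 15 | methyl (2E,4S,8R)-4,8-dimethyl-6-methylidene-17-phenylheptadec-2-enoate | COC(=O)/C=C/[C@@H](C)CC(=C)C[C@H](C)CCCCCCCCCc1ccccc1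
F7 | step 15 | methyl (2E,4S,6R,8R)-4,6,8-trimethyl-17-phenyl-6-[(triethylsilyl)peroxy]heptadec-2-enoate | COC(=O)/C=C/[C@@H](C)C[C@](C)(OO[Si](CC)(CC)CC)C[C@H](C)CCCCCCCCCc1ccccc1
F8 | step 15 | methyl 2-[(3S,4S,6R)-4,6-dimethyl-6-[(2R)-2-methyl-11-phenylundecyl]-1,2-dioxan-3-yl]acetate | C[C@H](CCCCCCCCCc1ccccc1)C[C@]1(C)C[C@H](C)[C@H](CC(=O)OC)OO1
F9 | step 14 | (4R)-4-(diphenylmethyl)-3-[(2E)-3-ethoxyprop-2-enoyl]-1,3-oxazolidin-2-one | CCO/C=C/C(=O)N1C(=O)OC[C@H]1C(c1ccccc1)c1ccccc1
F10 | step 9 | (3R,5R)-1-[(2-methoxypropan-2-yl)oxy]-3-[(2-methoxypropan-2-yl)peroxy]-3,5-dimethyl-14-phenyltetradecane | C[C@H](CCCCCCCCCc1ccccc1)C[C@](OOC(C)(C)OC)(C)CCOC(C)(C)OC
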